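**Retrosynthetic overview**
- Feature: the benzo ring of the tetralone is a p-hydroquinone (OH on C5 and C8) whose C4a–C8a edge is bridged by C1–C4, with the ketone at C1 and the peri-methoxynaphthyl group on the only stereocentre, C4. The target is therefore a constitutional isomer of the [4+2] adduct of p-benzoquinone with the dienol of a 4-naphthylbut-2-enal.
- Key disconnection: C4–C4a and C1–C8a, formed together in a catalytic enantioselective Diels–Alder reaction of a (1E,3E)-1-siloxy-4-naphthylbutadiene with p-benzoquinone. Enolisation to the hydroquinone (trapped as benzyl ethers), alkene saturation, oxidation at C1 and debenzylation follow.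
- Diene: 1,5-dimethoxynaphthalene is formylated (C4), demethylated para to the formyl group and benzylated, homologated by one carbon (C3), extended by a Wittig reaction (C2, C1) and silylated after γ-deprotonation.
- Ring order: the naphthalene and the six-carbon quinone ring are bought intact; the tetralone carbocycle is closed in the key step; the quinone-derived ring is aromatised directly afterwards.

Key step: step 8

Assumption: the sense of induction in step 8 is taken from the usual pre-transition-state model of the oxazaborolidinium catalyst and has not been verified for this diene; the (S)-proline-derived catalyst is written, and the (R)-catalyst replaces it without other change if the adducts prove to belong to the (5S) series.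

**Step 1**
Reactants: 1 1,5-dimethoxynaphthalene; 2 N,N-dimethylformamide
Product: 4 4,8-dimethoxynaphthalene-1-carbaldehyde, via (4,8-dimethoxynaphthalen-1-yl)methylidene-dimethyliminium dichlorophosphate 3 (not isolated)
Conditions: POCl3, DMF, toluene, 0 → 90 °C; then 2 M aq NaOH, 0 °C
Reagents that add atoms: N,N-dimethylformamide 2 (CN(C)C=O); water (O)
Why: Vilsmeier–Haack formylation; the chloroiminium ion attacks the free α-position para to a methoxy group (the two such sites are equivalent by symmetry), the deactivated iminium stops a second formylation, and aqueous hydrolysis releases the aldehyde.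

**Step 2**
Reactants: 4 4,8-dimethoxynaphthalene-1-carbaldehyde
Product: 5 4-hydroxy-8-methoxynaphthalene-1-carbaldehyde
Conditions: NaSEt, DMF, 110 °C; then 1 M HCl
Reagents that add atoms: none
Why: SN2 O-demethylation by thiolate; the 4-methoxy group is conjugated para to the formyl group (a vinylogous ester), so its aryloxide is the better leaving group, whereas the 8-methoxy group on the other ring has no such conjugation and should stay.

**Step 3**
Reactants: 5 4-hydroxy-8-methoxynaphthalene-1-carbaldehyde
Product: 6 4-(benzyloxy)-8-methoxynaphthalene-1-carbaldehyde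
Conditions: BnBr, K2CO3, DMF, rt
Reagents that add atoms: benzyl bromide (BrCc1ccccc1)
Why: Williamson ether synthesis on an acidic, unhindered naphthol.

**Step 4**
Reactants: 6 4-(benzyloxy)-8-methoxynaphthalene-1-carbaldehyde; 7 (methoxymethyl)triphenylphosphonium chloride
Product: 8 1-(benzyloxy)-5-methoxy-4-(2-methoxyethenyl)naphthalene (E/Z mixture)
Conditions: 7, KOtBu, THF, 0 °C; then 6, 0 °C → rt
Reagents that add atoms: (methoxymethyl)triphenylphosphonium chloride 7 (COC[P+](c1ccccc1)(c1ccccc1)c1ccccc1.[Cl-])
Why: Wittig methoxymethylenation; the reactive non-stabilised ylide should add to the non-enolisable, peri-hindered aldehyde, and the alkene geometry is irrelevant because both isomers hydrolyse to the same aldehyde.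

**Step 5**
Reactants: 8 1-(benzyloxy)-5-methoxy-4-(2-methoxyethenyl)naphthalene
Product: 9 2-[4-(benzyloxy)-8-methoxynaphthalen-1-yl]acetaldehyde
Conditions: 2 M aq HCl, THF, 50 °C; used directly in step 6
Reagents that add atoms: water (O)
Why: acid-catalysed enol ether hydrolysis (C-protonation at the benzylic carbon, hydration of the oxocarbenium ion, loss of methanol); the benzyl and methyl aryl ethers are stable to dilute acid.

**Step 6**
Reactants: 9 2-[4-(benzyloxy)-8-methoxynaphthalen-1-yl]acetaldehyde; 10 (triphenylphosphoranylidene)acetaldehyde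
Product: 11 (2E)-4-[4-(benzyloxy)-8-methoxynaphthalen-1-yl]but-2-enal
Conditions: 10 (1.1 equiv), toluene, 70 °C
Reagents that add atoms: (triphenylphosphoranylidene)acetaldehyde 10 (O=CC=P(c1ccccc1)(c1ccccc1)c1ccccc1)
Why: Wittig olefination with a stabilised ylide, E-selective; the saturated aldehyde reacts faster than the product enal, and any β,γ-isomer formed gives the same dienol ether in step 7.

**Step 7**
Reactants: 11 (2E)-4-[4-(benzyloxy)-8-methoxynaphthalen-1-yl]but-2-enal
Product: 12 {[(1E,3E)-4-[4-(benzyloxy)-8-methoxynaphthalen-1-yl]buta-1,3-dien-1-yl]oxy}(tert-butyl)dimethylsilane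
Conditions: TBSOTf, Et3N, CH2Cl2, 0 °C; aq NaHCO3 work-up
Reagents that add atoms: tert-butyldimethylsilyl triflate (CC(C)(C)[Si](C)(C)OS(=O)(=O)C(F)(F)F)
Why: soft γ-enolisation with O-silylation (silyl dienol ether formation); the O-silylated enal loses its benzylic γ-proton to Et3N, the s-trans enal gives the 1E enol ether and conjugation with the naphthalene gives the 3E alkene.

**Step 8**
Reactants: 12 (1E,3E)-silyl dienol ether; 13 p-benzoquinone
Product: 14 (4aR,5R,8S,8aR)-5-[4-(benzyloxy)-8-methoxynaphthalen-1-yl]-8-[(tert-butyldimethylsilyl)oxy]-4a,5,8,8a-tetrahydronaphthalene-1,4-dione (all-cis endo adduct)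
Conditions: 13 (2 equiv), (S)-o-tolyl-oxazaborolidine·HNTf2 (20 mol %), CH2Cl2, −78 °C
Reagents that add atoms: p-benzoquinone 13 (O=C1C=CC(=O)C=C1)
Why: The protonated oxazaborolidine binds one quinone carbonyl and lowers the LUMO of the adjacent C=C, so that the catalysed path should outrun the uncatalysed one at −78 °C; the reaction type is the known chiral-Lewis-acid-catalysed Diels–Alder reaction of quinones with 1-oxygenated butadienes, applied here to a diene that also carries an aryl group at its other terminus. The naphthyl-bearing diene carbon (largest HOMO coefficient) bonds first to the quinone carbon β to the bound carbonyl and the siloxy-bearing carbon then closes on the α carbon in an asynchronous, suprafacial [4+2] that forms C5–C4a and C8–C8a in one event and closes the six-membered carbocycle C5–C6–C7–C8–C8a–C4a. The E,E geometry places naphthyl and siloxy both outside, so C5 and C8 come out cis, the cis quinone alkene gives the cis ring fusion, and the endo transition state (secondary overlap of the diene with the enedione) puts both substituents on the face of the quinone ring, giving the all-cis adduct. The absolute configuration at C5, the later C4 of the target, is set by the catalyst, whose aryl group screens one face of the bound quinone; C8, C4a and C8a follow from C5 and are all erased later. The step needs face, endo and orientation selectivity to hold together: the catalyst supplies the first, the enedione the second and the siloxy donor the third, while the symmetry of benzoquinone removes any regiochemical question and its excess suppresses double addition. The peri-methoxy group twists the naphthyl out of the diene plane so that it turns its small C2–H edge toward the dienophile.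

**Step 9**
Reactants: 14 all-cis endo adduct
Product: 16 {[(1S,4S)-5,8-bis(benzyloxy)-4-[4-(benzyloxy)-8-methoxynaphthalen-1-yl]-1,4-dihydronaphthalen-1-yl]oxy}(tert-butyl)dimethylsilane (cis), via (5S,8S)-5-[4-(benzyloxy)-8-methoxynaphthalen-1-yl]-8-[(tert-butyldimethylsilyl)oxy]-5,8-dihydronaphthalene-1,4-diol 15 (not isolated)
Conditions: K2CO3, BnBr, nBu4NI (cat.), degassed DMF, 0 °C → rt, Ar
Reagents that add atoms: benzyl bromide (BrCc1ccccc1)
Why: base-mediated double enolisation of the enedione to the aromatic hydroquinone (erasing C4a and C8a) with Williamson O-benzylation in the same flask; fast capping of the phenoxides and exclusion of air are meant to forestall loss of silanol and oxidation to the quinone, and the two sp3 centres at C1 and C4 are not touched.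

**Step 10**
Reactants: 16 cis-1-siloxy-4-naphthyl-5,8-bis(benzyloxy)-1,4-dihydronaphthalene
Product: 17 {[(1S,4S)-5,8-bis(benzyloxy)-4-[4-(benzyloxy)-8-methoxynaphthalen-1-yl]-1,2,3,4-tetrahydronaphthalen-1-yl]oxy}(tert-butyl)dimethylsilane (cis)
Conditions: 2-nitrobenzenesulfonylhydrazide, Et3N, CH2Cl2, rt (repeated charges)
Reagents that add atoms: none
Why: diimide reduction (concerted syn transfer of two hydrogens to the unpolarised cis-alkene from the face opposite the naphthyl and siloxy groups); benzyl ethers, the benzylic C–O bond and the arenes are inert to diimide, and no stereocentre is created or touched.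

**Step 11**
Reactants: 17 cis-1-siloxy-4-naphthyl-5,8-bis(benzyloxy)tetralin
Product: 18 (1S,4S)-5,8-bis(benzyloxy)-4-[4-(benzyloxy)-8-methoxynaphthalen-1-yl]-1,2,3,4-tetrahydronaphthalen-1-ol
Conditions: TBAF, THF, 0 °C → rt; H2O work-up
Reagents that add atoms: none
Why: fluoride-mediated desilylation driven by Si–F bond formation; the non-acidic conditions avoid ionisation of the electron-rich benzylic C–O bond.

**Step 12**
Reactants: 18 benzylic alcohol
Product: 19 (4S)-5,8-bis(benzyloxy)-4-[4-(benzyloxy)-8-methoxynaphthalen-1-yl]-3,4-dihydronaphthalen-1(2H)-one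
Conditions: Dess–Martin periodinane, NaHCO3, CH2Cl2, 0 °C → rt
Reagents that add atoms: none
Why: Dess–Martin oxidation of the secondary benzylic alcohol under buffered, neutral conditions; because C2–C3 is already saturated, the C4 hydrogen is not γ to an enone and the stereocentre should be retained.

**Step 13**
Reactants: 19 tris(benzyl)-protected tetralone
Product: 20 (4S)-5,8-dihydroxy-4-(4-hydroxy-8-methoxynaphthalen-1-yl)-3,4-dihydronaphthalen-1(2H)-one (target)
Conditions: H2 (1 atm), 10 % Pd/C, EtOAc–MeOH, rt; work-up under Ar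
Reagents that add atoms: none
Why: palladium-catalysed hydrogenolysis of the three aryl benzyl ethers; the aryl methyl ether, the naphthalene and the conjugated ketone (hydrogen-bonded to the freed C8 hydroxyl) should survive at 1 atm in neutral solvent, and C4 is not involved.

**Compound list**
1 | 1,5-dimethoxynaphthalene | COc1cccc2c(OC)cccc12 | starting material
2 | N,N-dimethylformamide | CN(C)C=O | starting material
3 | (4,8-dimethoxynaphthalen-1-yl)methylidene-dimethyliminium dichlorophosphate | COc1cccc2c(OC)ccc(C=[N+](C)C)c12.[O-]P(=O)(Cl)Cl | intermediate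
4 | 4,8-dimethoxynaphthalene-1-carbaldehyde | COc1cccc2c(OC)ccc(C=O)c12 | intermediate
5 | 4-hydroxy-8-methoxynaphthalene-1-carbaldehyde | COc1cccc2c(O)ccc(C=O)c12 | intermediate
6 | 4-(benzyloxy)-8-methoxynaphthalene-1-carbaldehyde | COc1cccc2c(OCc3ccccc3)ccc(C=O)c12 | intermediate
7 | (methoxymethyl)triphenylphosphonium chloride | COC[P+](c1ccccc1)(c1ccccc1)c1ccccc1.[Cl-] | starting material
8 | 1-(benzyloxy)-5-methoxy-4-(2-methoxyethenyl)naphthalene (E/Z mixture) | COc1cccc2c(OCc3ccccc3)ccc(C=COC)c12 | intermediate
9 | 2-[4-(benzyloxy)-8-methoxynaphthalen-1-yl]acetaldehyde | COc1cccc2c(OCc3ccccc3)ccc(CC=O)c12 | intermediate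
10 | (triphenylphosphoranylidene)acetaldehyde | O=CC=P(c1ccccc1)(c1ccccc1)c1ccccc1 | starting material
11 | (2E)-4-[4-(benzyloxy)-8-methoxynaphthalen-1-yl]but-2-enal | COc1cccc2c(OCc3ccccc3)ccc(C/C=C/C=O)c12 | intermediate
12 | {[(1E,3E)-4-[4-(benzyloxy)-8-methoxynaphthalen-1-yl]buta-1,3-dien-1-yl]oxy}(tert-butyl)dimethylsilane | COc1cccc2c(OCc3ccccc3)ccc(/C=C/C=C/O[Si](C)(C)C(C)(C)C)c12 | intermediate
13 | p-benzoquinone | O=C1C=CC(=O)C=C1 | starting material
14 | (4aR,5R,8S,8aR)-5-[4-(benzyloxy)-8-methoxynaphthalen-1-yl]-8-[(tert-butyldimethylsilyl)oxy]-4a,5,8,8a-tetrahydronaphthalene-1,4-dione | O=C1C=CC(=O)[C@H]2[C@@H]1[C@@H](O[Si](C)(C)C(C)(C)C)C=C[C@H]2c1ccc(OCc2ccccc2)c2cccc(OC)c12 | intermediate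
15 | (5S,8S)-5-[4-(benzyloxy)-8-methoxynaphthalen-1-yl]-8-[(tert-butyldimethylsilyl)oxy]-5,8-dihydronaphthalene-1,4-diol | COc1cccc2c(OCc3ccccc3)ccc([C@@H]3C=C[C@H](O[Si](C)(C)C(C)(C)C)c4c(O)ccc(O)c43)c12 | intermediate
16 | {[(1S,4S)-5,8-bis(benzyloxy)-4-[4-(benzyloxy)-8-methoxynaphthalen-1-yl]-1,4-dihydronaphthalen-1-yl]oxy}(tert-butyl)dimethylsilane | COc1cccc2c(OCc3ccccc3)ccc([C@@H]3C=C[C@H](O[Si](C)(C)C(C)(C)C)c4c(OCc5ccccc5)ccc(OCc5ccccc5)c43)c12 | intermediate
17 | {[(1S,4S)-5,8-bis(benzyloxy)-4-[4-(benzyloxy)-8-methoxynaphthalen-1-yl]-1,2,3,4-tetrahydronaphthalen-1-yl]oxy}(tert-butyl)dimethylsilane | COc1cccc2c(OCc3ccccc3)ccc([C@@H]3CC[C@H](O[Si](C)(C)C(C)(C)C)c4c(OCc5ccccc5)ccc(OCc5ccccc5)c43)c12 | intermediate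
18 | (1S,4S)-5,8-bis(benzyloxy)-4-[4-(benzyloxy)-8-methoxynaphthalen-1-yl]-1,2,3,4-tetrahydronaphthalen-1-ol | COc1cccc2c(OCc3ccccc3)ccc([C@@H]3CC[C@H](O)c4c(OCc5ccccc5)ccc(OCc5ccccc5)c43)c12 | intermediate
19 | (4S)-5,8-bis(benzyloxy)-4-[4-(benzyloxy)-8-methoxynaphthalen-1-yl]-3,4-dihydronaphthalen-1(2H)-one | COc1cccc2c(OCc3ccccc3)ccc([C@@H]3CCC(=O)c4c(OCc5ccccc5)ccc(OCc5ccccc5)c43)c12 | intermediate
20 | (4S)-5,8-dihydroxy-4-(4-hydroxy-8-methoxynaphthalen-1-yl)-3,4-dihydronaphthalen-1(2H)-one | COc1cccc2c(O)ccc([C@@H]3CCC(=O)c4c(O)ccc(O)c43)c12 | target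

**Total step count:** 13
**Longest linear sequence:** 13 steps (from 1,5-dimethoxynaphthalene 1)

**Steps most likely to fail**

Step 8. Face discrimination by the catalyst may be insufficient at the hindered, twisted naphthyl terminus, the uncatalysed racemic cycloaddition may compete, or the acidic catalyst may desilylate the dienol ether. The fallback gives up catalytic control for a racemic synthesis and resolution; it sets out from 12 and 13 and comes back at 16. Uncatalysed cycloaddition (toluene, rt) should give the racemic all-cis adduct, that is 14 together with its enantiomer, the (4aS,5S,8R,8aS)-adduct F1. The conditions of step 9 applied to the racemate should pass through 15 and its enantiomer, the (5R,8R)-hydroquinone F2 (not isolated), and give 16 together with its enantiomer, the (1R,4R)-bis-benzyl ether F3. Preparative chromatography on a polysaccharide chiral stationary phase (SFC) then separates 16 from F3, and 16 continues at step 10.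

Step 9. The enolate or the ortho-phenoxide may expel silanol and the ring may then aromatise fully to a naphthalene, destroying the stereocentre; the hydroquinone may also oxidise in air before it is alkylated. The fallback sets out from 14 and comes back at 17. Acetylative enolisation (Ac2O, pyridine, DMAP cat., CH2Cl2, 0 °C) traps the hydroquinone without a free phenoxide as the (5S,8S)-dihydronaphthalene-1,4-diyl diacetate F4. Diimide reduction as in step 10 gives the tetralin diacetate F5. Only then, with the ring alkene gone and aromatisation no longer possible, are the acetates removed (K2CO3, degassed MeOH) to the tetralin hydroquinone F6 (not isolated), which is benzylated in the same flask (BnBr, K2CO3, DMF) to 17.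

Step 13. The aryl ketone may be over-reduced, the hindered peri benzyl ethers may cleave incompletely, or the product hydroquinone may oxidise during a long reaction. The fallback sets out from 19 and comes back at 20 without a new compound (F0): Lewis-acid debenzylation with BCl3 and pentamethylbenzene as cation scavenger (CH2Cl2, −78 °C), which involves no reduction and should leave the aryl methyl ether intact at this temperature.

**Further compounds**
F1 | step 8 | (4aS,5S,8R,8aS)-5-[4-(benzyloxy)-8-methoxynaphthalen-1-yl]-8-[(tert-butyldimethylsilyl)oxy]-4a,5,8,8a-tetrahydronaphthalene-1,4-dione | O=C1C=CC(=O)[C@@H]2[C@H]1[C@H](O[Si](C)(C)C(C)(C)C)C=C[C@@H]2c1ccc(OCc2ccccc2)c2cccc(OC)c12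
F2 | step 8 | (5R,8R)-5-[4-(benzyloxy)-8-methoxynaphthalen-1-yl]-8-[(tert-butyldimethylsilyl)oxy]-5,8-dihydronaphthalene-1,4-diol | COc1cccc2c(OCc3ccccc3)ccc([C@H]3C=C[C@@H](O[Si](C)(C)C(C)(C)C)c4c(O)ccc(O)c43)c12
F3 | step 8 | {[(1R,4R)-5,8-bis(benzyloxy)-4-[4-(benzyloxy)-8-methoxynaphthalen-1-yl]-1,4-dihydronaphthalen-1-yl]oxy}(tert-butyl)dimethylsilane | COc1cccc2c(OCc3ccccc3)ccc([C@H]3C=C[C@@H](O[Si](C)(C)C(C)(C)C)c4c(OCc5ccccc5)ccc(OCc5ccccc5)c43)c12
F4 | step 9 | (5S,8S)-5-[4-(benzyloxy)-8-methoxynaphthalen-1-yl]-8-[(tert-butyldimethylsilyl)oxy]-5,8-dihydronaphthalene-1,4-diyl diacetate | COc1cccc2c(OCc3ccccc3)ccc([C@@H]3C=C[C@H](O[Si](C)(C)C(C)(C)C)c4c(OC(C)=O)ccc(OC(C)=O)c43)c12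
F5 | step 9 | (5S,8S)-5-[4-(benzyloxy)-8-methoxynaphthalen-1-yl]-8-[(tert-butyldimethylsilyl)oxy]-5,6,7,8-tetrahydronaphthalene-1,4-diyl diacetate | COc1cccc2c(OCc3ccccc3)ccc([C@@H]3CC[C@H](O[Si](C)(C)C(C)(C)C)c4c(OC(C)=O)ccc(OC(C)=O)c43)c12
F6 | step 9 | (5S,8S)-5-[4-(benzyloxy)-8-methoxynaphthalen-1-yl]-8-[(tert-butyldimethylsilyl)oxy]-5,6,7,8-tetrahydronaphthalene-1,4-diol | COc1cccc2c(OCc3ccccc3)ccc([C@@H]3CC[C@H](O[Si](C)(C)C(C)(C)C)c4c(O)ccc(O)c43)c12
F0 | step 13 | none | none
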